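**Target:** (R)-3-(2-hydroxyheptadecyl)-5-methoxyphenol (the single stereocentre, C2 of the side chain, reads as R from the SMILES).

**Retrosynthetic overview**
- 8 ⇒ 6: the free phenol is released last by one O-demethylation of the symmetric 3,5-dimethoxyaryl group (both methyl ethers are equivalent, so there is no regiochemistry to control).
- 6 ⇒ 5: the C2–O bond and the only stereocentre come from an enantioselective anti-Markovnikov addition of water across the (E)-β-alkylstyrene.
- 5 ⇒ 1 + 2: the C1=C2 bond comes from a Wittig olefination of 3,5-dimethoxybenzaldehyde with the C16 ylide, followed by Z→E equilibration in the same pot.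
- No ring is formed; the benzene ring is bought with 1.

**Assumption:** the sense of induction of the new ion-pair catalyst in step 2 cannot be predicted; the antipode that gives the (R)-alcohol is used (both come from (R)- or (S)-BINOL).

**Step 1**
Reactants: 1 3,5-dimethoxybenzaldehyde; 2 hexadecyl(triphenyl)phosphonium bromide
Product: 5 (E)-1-(3,5-dimethoxyphenyl)heptadec-1-ene, via hexadecylidene(triphenyl)phosphorane 3 (not isolated), via (Z)-1-(3,5-dimethoxyphenyl)heptadec-1-ene 4 (not isolated)
Conditions: 2 (1.2 equiv), NaHMDS (1.15 equiv), THF, 0 °C; 1, −78 °C → rt; swap to heptane, filter off Ph3PO; then I2 (5 mol%), heptane, 80 °C; aq. Na2S2O3 wash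
Reagents that add atoms: none
Why: Wittig olefination of an aromatic aldehyde with a non-stabilised ylide gives the Z-rich alkene, and iodine-atom-catalysed Z→E isomerisation (reversible I• addition) then drives it to the conjugated thermodynamic E isomer (about 95:5 or better); no stereocentre is formed.

**Step 2**
Reactants: 5 (E)-1-(3,5-dimethoxyphenyl)heptadec-1-ene
Product: 6 (R)-1-(3,5-dimethoxyphenyl)heptadecan-2-ol
Conditions: preformed ion pair [3,6-di-tert-butyl-9-mesityl-10-phenylacridinium][IDPi] (5 mol%, antipode giving the (R)-alcohol; IDPi = confined BINOL-derived N-triflyl imidodiphosphorimidate anion), (PhS)2 (10 mol%), H2O (20 equiv, biphasic), CHCl3, 450 nm LEDs, Ar, 0 °C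
Reagents that add atoms: water, O
Why: Proposed new method: catalytic enantioselective anti-Markovnikov hydration of a β-alkylstyrene by counteranion-directed photoredox catalysis — the excited acridinium oxidises 5 to its radical cation, which in water-saturated CHCl3 stays tightly paired with the confined chiral IDPi anion; water attacks the homobenzylic carbon (the position that leaves a benzylic radical) on the face the anion leaves open, so this C–O bond formation sets the (R) centre; the anion takes up the oxonium proton, PhSH transfers H• to the benzylic radical (a CH2, so no second centre), and PhS• reoxidises the acridine radical while the thiolate is reprotonated by the IDPi acid, closing both cycles; the closest known reaction types are the racemic acridinium/disulfide anti-Markovnikov hydration of styrenes and chiral-counteranion-controlled radical-cation cycloadditions of styrenes.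

**Step 3**
Reactants: 6 (R)-1-(3,5-dimethoxyphenyl)heptadecan-2-ol
Product: 8 (R)-3-(2-hydroxyheptadecyl)-5-methoxyphenol, via sodium 3-[(2R)-2-hydroxyheptadecyl]-5-methoxyphenolate 7 (not isolated)
Conditions: NaSEt (4 equiv), DMF, 140 °C; then aq. HCl, 0 °C
Reagents that add atoms: none
Why: Nucleophilic O-demethylation (SN2 attack of ethanethiolate at the methyl group of an aryl methyl ether) stops cleanly after one methyl because the phenolate formed makes the second aryloxide a far poorer leaving group; the unactivated secondary carbinol has no pathway to epimerise, so the (R) centre is carried through unchanged.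

**Compound list**
1 | 3,5-dimethoxybenzaldehyde | COc1cc(C=O)cc(OC)c1 | starting material
2 | hexadecyl(triphenyl)phosphonium bromide | CCCCCCCCCCCCCCCC[P+](c1ccccc1)(c1ccccc1)c1ccccc1.[Br-] | starting material
3 | hexadecylidene(triphenyl)phosphorane | CCCCCCCCCCCCCCCC=P(c1ccccc1)(c1ccccc1)c1ccccc1 | intermediate
4 | (Z)-1-(3,5-dimethoxyphenyl)heptadec-1-ene | CCCCCCCCCCCCCCC/C=C\c1cc(OC)cc(OC)c1 | intermediate
5 | (E)-1-(3,5-dimethoxyphenyl)heptadec-1-ene | CCCCCCCCCCCCCCC/C=C/c1cc(OC)cc(OC)c1 | intermediate
6 | (R)-1-(3,5-dimethoxyphenyl)heptadecan-2-ol | CCCCCCCCCCCCCCC[C@@H](O)Cc1cc(OC)cc(OC)c1 | intermediate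
7 | sodium 3-[(2R)-2-hydroxyheptadecyl]-5-methoxyphenolate | CCCCCCCCCCCCCCC[C@@H](O)Cc1cc([O-])cc(OC)c1.[Na+] | intermediate
8 | (R)-3-(2-hydroxyheptadecyl)-5-methoxyphenol | CCCCCCCCCCCCCCC[C@@H](O)Cc1cc(O)cc(OC)c1 | target

**Total step count:** 3
**Longest linear sequence:** 3

**Steps most likely to fail**

Step 2 (the proposed new hydration) is the main risk. Ion pairing may be too loose in the wet medium, giving low ee. The transient IDPi acid may open a racemic Markovnikov pathway. The product arene may be over-oxidised, and its radical cation can fragment at C1–C2, so conversion must be stopped once 5 is consumed. The fallback uses known chemistry, sets out from 5 and comes back at 6. Shi epoxidation of 5 (D-fructose-derived ketone 30 mol%, Oxone, K2CO3, MeCN/dimethoxymethane/aqueous buffer pH 10.5, 0 °C) gives (2R,3R)-2-(3,5-dimethoxyphenyl)-3-pentadecyloxirane F1, the same sense as with trans-β-methylstyrene. Hydrogenolysis (H2 1 atm, 10% Pd/C, EtOAc, rt) then cleaves only the benzylic C–O bond and leaves the C2–O bond and its configuration untouched, giving 6.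

Step 3 (mono-demethylation) may over-demethylate to the resorcinol or be hard to purify at the final, amphiphilic stage. The fallback moves the demethylation ahead of the stereocentre and ends with a mild deprotection; it sets out from 5 and comes back at 8. NaSEt in DMF at 140 °C with acidic work-up converts 5 into (E)-3-(heptadec-1-en-1-yl)-5-methoxyphenol F2. TBSCl and imidazole in DMF give (E)-tert-butyl[3-(heptadec-1-en-1-yl)-5-methoxyphenoxy]dimethylsilane F3. Hydration as in step 2 (or epoxidation and hydrogenolysis as in the step 2 fallback) gives (R)-1-[3-(tert-butyldimethylsilyloxy)-5-methoxyphenyl]heptadecan-2-ol F4. TBAF in THF at 0 °C then releases 8.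

Step 1 (Wittig and isomerisation) may leave residual Z isomer or give traces of ring iodination. The fallback replaces olefination by addition and elimination; it sets out from 1 and comes back at 5. Hexadecylmagnesium bromide (from 1-bromohexadecane and Mg) in THF at 0 °C adds to 1 to give racemic 1-(3,5-dimethoxyphenyl)heptadecan-1-ol F5. Catalytic p-TsOH in toluene at reflux (Dean–Stark, dilute) dehydrates it through the benzylic cation to the conjugated E alkene 5.

**Further compounds**
F1 | step 2 | (2R,3R)-2-(3,5-dimethoxyphenyl)-3-pentadecyloxirane | CCCCCCCCCCCCCCC[C@H]1O[C@@H]1c1cc(OC)cc(OC)c1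
F2 | step 3 | (E)-3-(heptadec-1-en-1-yl)-5-methoxyphenol | CCCCCCCCCCCCCCC/C=C/c1cc(O)cc(OC)c1
F3 | step 3 | (E)-tert-butyl[3-(heptadec-1-en-1-yl)-5-methoxyphenoxy]dimethylsilane | CCCCCCCCCCCCCCC/C=C/c1cc(O[Si](C)(C)C(C)(C)C)cc(OC)c1
F4 | step 3 | (R)-1-[3-(tert-butyldimethylsilyloxy)-5-methoxyphenyl]heptadecan-2-ol | CCCCCCCCCCCCCCC[C@@H](O)Cc1cc(O[Si](C)(C)C(C)(C)C)cc(OC)c1
F5 | step 1 | 1-(3,5-dimethoxyphenyl)heptadecan-1-ol (racemic) | CCCCCCCCCCCCCCCCC(O)c1cc(OC)cc(OC)c1
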